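**Retrosynthetic overview**

- The route rests on the 4-hydroxy-2-pyrone ring. C2, C3 (bearing the arylmethyl group) and C4 are a malonyl unit. C5 (methyl), C6 (ethyl) and O1 are the enol carbons and oxygen of the symmetric ketone pentan-3-one.
- Last operation: the two methyl ethers flanking the aryl ketone in trimethyl ether 13 are removed by chelation-directed BCl3 cleavage. The methoxy group para to the ketone stays.
- Key disconnection: C4–C5 and O1–C2 of the pyrone, giving arylmethylmalonyl dichloride 9 and silyl enol ether 11. The benzene ring is bought, and the pyrone is the only ring formed (step 8).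
- Dichloride 9 comes from malonic acid 8, which comes from dibenzyl ester 7. The (R)-2-methylbutanoyl group enters by Friedel–Crafts acylation of the symmetric benzylmalonate 4, after the chain is in place, so the stereocentre passes through few steps.
- Ester 4 comes from 2,4,6-trimethoxybenzaldehyde and dibenzyl malonate by Knoevenagel condensation and conjugate reduction. The single stereocentre is taken from (2R)-2-methylbutanoic acid.

Key step: step 8

Remark: (2R)-2-methylbutanoic acid is assumed to be bought as the single enantiomer. Enol ether 11 is drawn as its Z isomer; the E isomer gives the same pyrone because C5 and C6 end up sp2, so a mixture of isomers may be used.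

**Route**

Step 1
Reactants: 1 2,4,6-trimethoxybenzaldehyde; 2 dibenzyl malonate
Product: 3 dibenzyl 2-[(2,4,6-trimethoxyphenyl)methylidene]propanedioate
Conditions: piperidine (0.2 equiv), AcOH (0.2 equiv), toluene, reflux, Dean–Stark
Reagents that add atoms: none
Why: Knoevenagel condensation, in which piperidinium acetate activates the hindered, electron-rich aldehyde as its iminium ion and azeotropic removal of water should drive the condensation with the malonate to completion; no stereocentre is involved.

Step 2
Reactants: 3 dibenzyl 2-[(2,4,6-trimethoxyphenyl)methylidene]propanedioate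
Product: 4 dibenzyl 2-[(2,4,6-trimethoxyphenyl)methyl]propanedioate
Conditions: NaBH4, THF/i-PrOH, 0 °C; then aq. NH4Cl
Reagents that add atoms: none
Why: Conjugate reduction, since the alkylidene malonate is a doubly activated Michael acceptor that NaBH4 should reduce at the benzylic carbon at 0 °C, where the benzyl esters are not attacked.

Step 3
Reactants: 5 (2R)-2-methylbutanoic acid
Product: 6 (2R)-2-methylbutanoyl chloride
Conditions: (COCl)2 (1.05 equiv), DMF (cat.), CH2Cl2, 0 °C → rt; short-path distillation
Reagents that add atoms: oxalyl chloride, O=C(Cl)C(Cl)=O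
Why: Acid chloride formation under chloroiminium (Vilsmeier-type) catalysis should proceed without base, so no ketene can form and the (R) centre from the chiral pool is kept.

Step 4
Reactants: 4 dibenzyl 2-[(2,4,6-trimethoxyphenyl)methyl]propanedioate; 6 (2R)-2-methylbutanoyl chloride
Product: 7 dibenzyl 2-({2,4,6-trimethoxy-3-[(2R)-2-methylbutanoyl]phenyl}methyl)propanedioate
Conditions: SnCl4 (2.2 equiv), CH2Cl2, −30 → 0 °C; then cold 1 M HCl
Reagents that add atoms: none
Why: Friedel–Crafts acylation, in which the two open ring positions of 4 are equivalent and each is activated by two ortho and one para methoxy group, so a single mono-ketone is expected (the new carbonyl deactivates the ring), and the low temperature is meant to spare the benzyl esters, the methyl ethers and the (R) centre brought in with 6.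

Step 5
Reactants: 7 dibenzyl 2-({2,4,6-trimethoxy-3-[(2R)-2-methylbutanoyl]phenyl}methyl)propanedioate
Product: 8 2-({2,4,6-trimethoxy-3-[(2R)-2-methylbutanoyl]phenyl}methyl)propanedioic acid
Conditions: H2 (1 atm), 10% Pd/C, EtOAc, rt
Reagents that add atoms: none
Why: Hydrogenolysis of the two benzyl esters over Pd/C should free the malonic acid under neutral conditions at room temperature, where the hindered, twisted aryl ketone is not reduced, the diacid does not decarboxylate and the (R) centre sees neither acid nor base.

Step 6
Reactants: 8 2-({2,4,6-trimethoxy-3-[(2R)-2-methylbutanoyl]phenyl}methyl)propanedioic acid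
Product: 9 2-({2,4,6-trimethoxy-3-[(2R)-2-methylbutanoyl]phenyl}methyl)propanedioyl dichloride
Conditions: (COCl)2 (2.2 equiv), DMF (cat.), CH2Cl2, 0 °C → rt; concentrate, use crude
Reagents that add atoms: oxalyl chloride, O=C(Cl)C(Cl)=O
Why: Acid chloride formation with oxalyl chloride and catalytic DMF converts both carboxyl groups, and because both positions ortho to the benzylic carbon carry methoxy groups the dichloride cannot cyclise onto its own ring.

Step 7
Reactants: 10 pentan-3-one
Product: 11 (Z)-3-(trimethylsilyloxy)pent-2-ene
Conditions: TMSOTf, Et3N, CH2Cl2, 0 °C; pentane extraction, distillation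
Reagents that add atoms: trimethylsilyl trifluoromethanesulfonate, C[Si](C)(C)OS(=O)(=O)C(F)(F)F
Why: Soft enolisation and O-silylation of the symmetric ketone gives a single constitutional enol ether, whose double-bond geometry has no consequence later.

Step 8
Reactants: 9 2-({2,4,6-trimethoxy-3-[(2R)-2-methylbutanoyl]phenyl}methyl)propanedioyl dichloride; 11 (Z)-3-(trimethylsilyloxy)pent-2-ene
Product: 13 6-ethyl-4-hydroxy-5-methyl-3-({2,4,6-trimethoxy-3-[(2R)-2-methylbutanoyl]phenyl}methyl)-2H-pyran-2-one, via 3,5-dioxoheptanoyl chloride 12 (not isolated)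
Conditions: 11 (1.3 equiv), Et2O/CH2Cl2, −78 °C → rt, no base; then H2O
Reagents that add atoms: none
Why: The nucleophilic carbon of enol ether 11 attacks one acyl chloride of 9 (or the chlorocarbonyl ketene formed from 9 by loss of HCl) and chloride removes the silyl group as Me3SiCl, which gives diketo acid chloride 12 with the C4–C5 bond in place. The C6 carbonyl of 12 then enolises and its oxygen attacks the remaining acyl chloride in a 6-exo-trig lactonisation that forms O1–C2, and tautomerisation to the aromatic 4-hydroxy-2-pyrone makes the closure irreversible. The closest known reaction type is the synthesis of 4-hydroxy-2-pyrones from silyl enol ethers or ketones and malonyl dichlorides, 2-substituted ones included. No stereocentre is created, because the two sp3 carbons of 12 become sp2, and the (R) centre next to the hindered aryl ketone should be untouched since no base is present and the temperature is low. The step needs C-acylation over O-acylation of the enol ether and one enol ether per malonyl unit; the first should follow from the soft carbon terminus of the silyl enol ether, the second from intramolecular capture of the second acyl chloride being faster than attack by another enol ether. The ethyl and methyl groups fall on C6 and C5 without a regiochemical choice because pentan-3-one is symmetric, and the arylmethyl group is fixed at C3 because it sits on the central malonyl carbon.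

Step 9
Reactants: 13 6-ethyl-4-hydroxy-5-methyl-3-({2,4,6-trimethoxy-3-[(2R)-2-methylbutanoyl]phenyl}methyl)-2H-pyran-2-one
Product: 14 3-({2,4-dihydroxy-6-methoxy-3-[(2R)-2-methylbutanoyl]phenyl}methyl)-6-ethyl-4-hydroxy-5-methyl-2H-pyran-2-one
Conditions: BCl3 (1 M in CH2Cl2, 5 equiv), CH2Cl2, −78 °C → rt; then ice-cold 1 M HCl
Reagents that add atoms: none
Why: Chelation-directed Lewis-acid ether cleavage, in which boron bound to the ketone oxygen reaches the oxygen of each flanking methoxy group through a six-membered chelate and chloride removes the methyl group, whereas the methoxy group para to the ketone has no such partner and should stay; the (R) centre is exposed to no base.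

**Compound list**

1 | 2,4,6-trimethoxybenzaldehyde | COc1cc(OC)c(C=O)c(OC)c1 | starting material
2 | dibenzyl malonate | O=C(CC(=O)OCc1ccccc1)OCc1ccccc1 | starting material
3 | dibenzyl 2-[(2,4,6-trimethoxyphenyl)methylidene]propanedioate | COc1cc(OC)c(C=C(C(=O)OCc2ccccc2)C(=O)OCc2ccccc2)c(OC)c1 | intermediate
4 | dibenzyl 2-[(2,4,6-trimethoxyphenyl)methyl]propanedioate | COc1cc(OC)c(CC(C(=O)OCc2ccccc2)C(=O)OCc2ccccc2)c(OC)c1 | intermediate
5 | (2R)-2-methylbutanoic acid | CC[C@@H](C)C(=O)O | starting material
6 | (2R)-2-methylbutanoyl chloride | CC[C@@H](C)C(Cl)=O | intermediate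
7 | dibenzyl 2-({2,4,6-trimethoxy-3-[(2R)-2-methylbutanoyl]phenyl}methyl)propanedioate | CC[C@@H](C)C(=O)c1c(OC)cc(OC)c(CC(C(=O)OCc2ccccc2)C(=O)OCc2ccccc2)c1OC | intermediate
8 | 2-({2,4,6-trimethoxy-3-[(2R)-2-methylbutanoyl]phenyl}methyl)propanedioic acid | CC[C@@H](C)C(=O)c1c(OC)cc(OC)c(CC(C(=O)O)C(=O)O)c1OC | intermediate
9 | 2-({2,4,6-trimethoxy-3-[(2R)-2-methylbutanoyl]phenyl}methyl)propanedioyl dichloride | CC[C@@H](C)C(=O)c1c(OC)cc(OC)c(CC(C(Cl)=O)C(Cl)=O)c1OC | intermediate
10 | pentan-3-one | CCC(=O)CC | starting material
11 | (Z)-3-(trimethylsilyloxy)pent-2-ene | C/C=C(/CC)O[Si](C)(C)C | intermediate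
12 | 4-methyl-3,5-dioxo-2-({2,4,6-trimethoxy-3-[(2R)-2-methylbutanoyl]phenyl}methyl)heptanoyl chloride (mixture of isomers at C2 and C4, not isolated) | CCC(=O)C(C)C(=O)C(Cc1c(OC)cc(OC)c(C(=O)[C@H](C)CC)c1OC)C(Cl)=O | intermediate
13 | 6-ethyl-4-hydroxy-5-methyl-3-({2,4,6-trimethoxy-3-[(2R)-2-methylbutanoyl]phenyl}methyl)-2H-pyran-2-one | CCc1oc(=O)c(Cc2c(OC)cc(OC)c(C(=O)[C@H](C)CC)c2OC)c(O)c1C | intermediate
14 | 3-({2,4-dihydroxy-6-methoxy-3-[(2R)-2-methylbutanoyl]phenyl}methyl)-6-ethyl-4-hydroxy-5-methyl-2H-pyran-2-one | CCc1oc(=O)c(Cc2c(OC)cc(O)c(C(=O)[C@H](C)CC)c2O)c(O)c1C | target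

**Step count and risks**

Total steps: 9. Longest linear sequence: 7 steps (steps 1, 2, 4, 5, 6, 8 and 9, from 2,4,6-trimethoxybenzaldehyde).

Steps most likely to fail:

1. Step 8. The enol ether may be acylated on oxygen instead of carbon, the intermediate acid chloride may be captured by a second enol ether, HCl may strip the silyl group before acylation, or the dichloride may oligomerise through its chlorocarbonyl ketene. The fallback makes the pyrone first and joins it to the aryl unit at C3; it sets out from 6 and 11 and comes back at 13.
   - Friedel–Crafts acylation of 1,3,5-trimethoxybenzene with 6 (SnCl4, CH2Cl2, −30 °C) should give (2R)-2-methyl-1-(2,4,6-trimethoxyphenyl)butan-1-one F1.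
   - Vilsmeier–Haack formylation (POCl3, DMF, 0 °C → rt) at one of its two equivalent ring positions should give 2,4,6-trimethoxy-3-[(2R)-2-methylbutanoyl]benzaldehyde F2.
   - Separately, 11 and unsubstituted malonyl dichloride (Et2O, −78 °C → rt), the parent case of this annulation, should give 6-ethyl-4-hydroxy-5-methyl-2H-pyran-2-one F3.
   - Three-component reductive alkylation of F3 with F2 and diethyl 2,6-dimethyl-1,4-dihydropyridine-3,5-dicarboxylate (Hantzsch ester; L-proline cat., CH2Cl2, rt) would then give 13 by Knoevenagel condensation at C3 followed by hydride transfer to the arylidene pyrandione, and step 9 follows as planned.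

2. Step 9. The second ether cleavage may stall once the ketone oxygen is tied up in the first boron chelate, and more forcing treatment may remove the third methyl ether or break the aryl–CH2–pyrone bridge. The fallback avoids late demethylation by joining a free phenol to the pyrone through a methylene unit; it sets out from 6 and comes back at 14.
   - Friedel–Crafts acylation of phloroglucinol with 6 (AlCl3, CH2Cl2/MeNO2) should give (2R)-2-methyl-1-(2,4,6-trihydroxyphenyl)butan-1-one F4.
   - Methylation of the one hydroxyl that is not hydrogen-bonded to the ketone (Me2SO4, 1 equiv, K2CO3, acetone) should give (2R)-1-(2,6-dihydroxy-4-methoxyphenyl)-2-methylbutan-1-one F5.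
   - Pyrone F3, prepared as in the fallback to step 8, would be treated with N,N-dimethylmethyleneiminium iodide (MeCN, rt) to give 3-[(dimethylamino)methyl]-6-ethyl-4-hydroxy-5-methyl-2H-pyran-2-one F6.
   - On warming with F5, F6 should lose dimethylamine to a 3-methylenepyran-2,4-dione that alkylates one of the two equivalent ring carbons of F5 (Mannich base elimination, then Michael addition), giving 14 directly.

3. Step 4. The tin halide may cleave the benzyl esters, and the benzyl cations set free may alkylate the electron-rich ring. The fallback carries the malonate as allyl esters, which are inert to SnCl4 and are removed without hydrogen; it sets out from 1 and 6 and comes back at 8.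
   - Knoevenagel condensation of 1 with commercial diallyl malonate (piperidine, AcOH, toluene, reflux) should give diallyl 2-[(2,4,6-trimethoxyphenyl)methylidene]propanedioate F7.
   - Conjugate reduction with NaBH4 (THF/i-PrOH, 0 °C) should give diallyl 2-[(2,4,6-trimethoxyphenyl)methyl]propanedioate F8.
   - Acylation with 6 under the conditions of step 4 should give diallyl 2-({2,4,6-trimethoxy-3-[(2R)-2-methylbutanoyl]phenyl}methyl)propanedioate F9.
   - Allyl transfer to morpholine catalysed by Pd(PPh3)4 (THF, rt) would release malonic acid 8.

Further compounds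
F1 | step 8 | (2R)-2-methyl-1-(2,4,6-trimethoxyphenyl)butan-1-one | CC[C@@H](C)C(=O)c1c(OC)cc(OC)cc1OC
F2 | step 8 | 2,4,6-trimethoxy-3-[(2R)-2-methylbutanoyl]benzaldehyde | CC[C@@H](C)C(=O)c1c(OC)cc(OC)c(C=O)c1OC
F3 | step 8 | 6-ethyl-4-hydroxy-5-methyl-2H-pyran-2-one | CCc1oc(=O)cc(O)c1C
F4 | step 9 | (2R)-2-methyl-1-(2,4,6-trihydroxyphenyl)butan-1-one | CC[C@@H](C)C(=O)c1c(O)cc(O)cc1O
F5 | step 9 | (2R)-1-(2,6-dihydroxy-4-methoxyphenyl)-2-methylbutan-1-one | CC[C@@H](C)C(=O)c1c(O)cc(OC)cc1O
F6 | step 9 | 3-[(dimethylamino)methyl]-6-ethyl-4-hydroxy-5-methyl-2H-pyran-2-one | CCc1oc(=O)c(CN(C)C)c(O)c1C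
F7 | step 4 | diallyl 2-[(2,4,6-trimethoxyphenyl)methylidene]propanedioate | COc1cc(OC)c(C=C(C(=O)OCC=C)C(=O)OCC=C)c(OC)c1
F8 | step 4 | diallyl 2-[(2,4,6-trimethoxyphenyl)methyl]propanedioate | COc1cc(OC)c(CC(C(=O)OCC=C)C(=O)OCC=C)c(OC)c1
F9 | step 4 | diallyl 2-({2,4,6-trimethoxy-3-[(2R)-2-methylbutanoyl]phenyl}methyl)propanedioate | CC[C@@H](C)C(=O)c1c(OC)cc(OC)c(CC(C(=O)OCC=C)C(=O)OCC=C)c1OC
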